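**Plan**

- Cuts, in retrosynthetic order: (a) C7–OOH with the C5=C6 shift, an ene retron that leads back to the prenyl end (C6=C7) of dienol 16; (b) C1–C2 together with C3–CH3, which leads to terminal alkyne 12, a methyl–aluminium reagent and the coumarin O–CH2Cl ether 4; (c) the alkyne–C4 bond, from a Weinreb amide and a silylacetylide; (d) the pyranone ring, from an o-hydroxyacetophenone and diethyl carbonate.
- Enabling feature: the unit O–CH2(C1)–CH(C2)=C(C3)(CH3)– has C2 carrying only H and C1 cis to the methyl. This is what syn addition of CH3–Al across a terminal alkyne (C2≡C3) leaves after C-alkylation at C2. The benzopyranone ring is a bystander that supplies the electrophile.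
- Forward order: the pyranone ring is closed first and O-chloromethylated. The chain is built from acid to Weinreb amide, ynone, (R)-carbinol and silyl ether. One flask then installs the C3 methyl and joins the two halves, followed by desilylation and photooxygenation last.
- Stereochemistry: C4 (R) comes from Noyori transfer hydrogenation of the ynone and is carried unchanged; 2E comes from syn-carbometalation and retentive alkylation; 5E comes from the ene transition state.

Key step: step 8

Remark: compounds 1 and 5, chloromethyl chlorosulfate and the (R,R)-TsDPEN–Ru catalyst are taken as catalogue items. Locants C1–C8 refer to the octadienyl chain (C1 = OCH2).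

**Route**

Step 1
Reactants: 1 1-(2-hydroxy-6-methylphenyl)ethan-1-one
Product: 3 4-hydroxy-5-methyl-2H-chromen-2-one, via beta-keto ester 2 (not isolated)
Conditions: NaH, (EtO)2CO, toluene, 110 °C; then 2 M HCl
Reagents that add atoms: diethyl carbonate CCOC(=O)OCC
Why: Claisen-type C-ethoxycarbonylation of the ketone enolate followed by lactonisation of the phenoxide onto the new ester (6-exo-trig acyl substitution) is the standard 4-hydroxycoumarin synthesis from o-hydroxyacetophenones, and the 6-methyl group ends up at C5.

Step 2
Reactants: 3 4-hydroxy-5-methyl-2H-chromen-2-one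
Product: 4 4-(chloromethoxy)-5-methyl-2H-chromen-2-one
Conditions: ClCH2OSO2Cl, NaHCO3, n-Bu4NHSO4 (cat.), CH2Cl2/H2O, 0 °C to rt
Reagents that add atoms: chloromethyl chlorosulfate ClCOS(=O)(=O)Cl
Why: The acidic 4-hydroxycoumarin behaves as a vinylogous carboxylic acid, so phase-transfer SN2 displacement of chlorosulfate (chloromethyl ester synthesis) should apply, the hard sulfonate-type electrophile favouring O- over C3-alkylation.

Step 3
Reactants: 5 4-methylpent-3-enoic acid
Product: 7 N-methoxy-N,4-dimethylpent-3-enamide, via acyl imidazole 6 (not isolated)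
Conditions: CDI, CH2Cl2, rt; then MeNH(OMe)·HCl, rt
Reagents that add atoms: 1,1'-carbonyldiimidazole O=C(n1ccnc1)n1ccnc1 (atoms only in intermediate 6); N,O-dimethylhydroxylamine hydrochloride CNOC.Cl
Why: Amide formation through the acyl imidazolide runs under near-neutral conditions, which should keep the β,γ-double bond out of conjugation.

Step 4
Reactants: 7 N-methoxy-N,4-dimethylpent-3-enamide
Product: 9 6-methyl-1-(trimethylsilyl)hept-5-en-1-yn-3-one, via tetrahedral lithium adduct 8 (not isolated)
Conditions: TMS–C≡CH, n-BuLi, THF, −78 °C; then 7, −78 to 0 °C; cold 1 M HCl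
Reagents that add atoms: ethynyltrimethylsilane C#C[Si](C)(C)C; n-butyllithium [Li]CCCC (lithium only in intermediate 8)
Why: Weinreb ketone synthesis, in which the chelated tetrahedral adduct 8 resists over-addition and collapses to the ynone only on the cold acidic quench.

Step 5
Reactants: 9 6-methyl-1-(trimethylsilyl)hept-5-en-1-yn-3-one
Product: 10 (3R)-6-methyl-1-(trimethylsilyl)hept-5-en-1-yn-3-ol
Conditions: Ru[(R,R)-TsDPEN](p-cymene) (2 mol%), i-PrOH, rt
Reagents that add atoms: none
Why: Noyori asymmetric transfer hydrogenation of an alkynyl ketone delivers hydride and proton through a six-membered outer-sphere transition state that distinguishes the alkynyl from the CH2 substituent, so by the established sense for alkyl alkynyl ketones the (R,R)-ligand should give the (3R)-carbinol (to be confirmed by Mosher analysis), and the base-free conditions should leave the skipped enone unisomerised.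

Step 6
Reactants: 10 (3R)-6-methyl-1-(trimethylsilyl)hept-5-en-1-yn-3-ol
Product: 11 (3R)-6-methylhept-5-en-1-yn-3-ol
Conditions: K2CO3 (cat.), MeOH, 0 °C to rt
Reagents that add atoms: none
Why: Methoxide attack at silicon cleaves the alkynyl C–Si bond (protodesilylation) without touching the carbinol centre.

Step 7
Reactants: 11 (3R)-6-methylhept-5-en-1-yn-3-ol
Product: 12 tert-butyl(dimethyl){[(3R)-6-methylhept-5-en-1-yn-3-yl]oxy}silane
Conditions: TBSCl, imidazole, DMF, rt
Reagents that add atoms: tert-butyldimethylsilyl chloride CC(C)(C)[Si](C)(C)Cl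
Why: Standard imidazole-promoted silylation masks the hydroxyl so that it neither consumes the aluminium reagent nor competes as an oxygen nucleophile in step 8.

Step 8
Reactants: 12 tert-butyl(dimethyl){[(3R)-6-methylhept-5-en-1-yn-3-yl]oxy}silane; 4 4-(chloromethoxy)-5-methyl-2H-chromen-2-one
Product: 15 4-{[(2E,4R)-4-[(tert-butyldimethylsilyl)oxy]-3,7-dimethylocta-2,6-dien-1-yl]oxy}-5-methyl-2H-chromen-2-one, via alkenylalane 13 (not isolated), via lithium alanate 14 (not isolated)
Conditions: AlMe3, Cp2ZrCl2 (cat.), CH2Cl2, 0 °C to rt; evaporate excess AlMe3; n-BuLi, hexane/THF, −78 °C; then 4, THF, −78 to 0 °C; aq. Rochelle salt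
Reagents that add atoms: trimethylaluminium C[Al](C)C; n-butyllithium [Li]CCCC (atoms only in intermediate 14)
Why: The Zr/Al methyl species adds CH3–metal syn across the terminal C≡C of 12 (methyl to the internal carbon, metal to the terminal CH) to give the (E)-alkenylalane 13, and n-BuLi converts this into the more nucleophilic alanate 14, whose alkenyl carbon displaces chloride from the O–CH2–Cl carbon of 4 with retention at the sp2 carbon, so that the C3–CH3 bond, the 2E olefin and the bond uniting the two halves arise in one flask. The closest known reaction type is the Negishi carboalumination of a terminal alkyne with ate-complex alkylation by a chloromethyl ether, which gives (E)-3-methylalk-2-enyl ethers. No ring is closed and no stereocentre is created; the only stereochemical element formed, the trisubstituted olefin, is fixed by the syn-carbometalation and the retentive C–Al to C–C exchange, and C4 is carried through unchanged as its silyl ether. Regioselectivity of the methylmetalation is secured by the terminal alkyne (metal to the unsubstituted carbon), and the trisubstituted 6,7-olefin is inert to this catalyst. Chemoselectivity in the alkylation (CH2–Cl against the lactone carbonyl or C4 of the coumarin) rests on the high SN2 reactivity of the vinylogous acyloxymethyl chloride at −78 °C, on removal of excess AlMe3 before ate formation, and on all n-BuLi being bound in 14 before 4 is added. A Pd(0)- or Ni(0)-catalysed coupling is avoided on purpose, because such catalysts would ionise the allyl aryl ether of 15, whose aryloxide is a carboxylate-like leaving group.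

Step 9
Reactants: 15 4-{[(2E,4R)-4-[(tert-butyldimethylsilyl)oxy]-3,7-dimethylocta-2,6-dien-1-yl]oxy}-5-methyl-2H-chromen-2-one
Product: 16 4-{[(2E,4R)-4-hydroxy-3,7-dimethylocta-2,6-dien-1-yl]oxy}-5-methyl-2H-chromen-2-one
Conditions: TBAF, AcOH, THF, 0 °C to rt
Reagents that add atoms: none
Why: Fluoride-driven Si–O cleavage, buffered with acetic acid, should spare the lactone and the allyl aryl ether and leave the C4 configuration untouched.

Step 10
Reactants: 16 4-{[(2E,4R)-4-hydroxy-3,7-dimethylocta-2,6-dien-1-yl]oxy}-5-methyl-2H-chromen-2-one
Product: 17 4-{[(2E,4R,5E)-7-hydroperoxy-4-hydroxy-3,7-dimethylocta-2,5-dien-1-yl]oxy}-5-methyl-2H-chromen-2-one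
Conditions: O2, TPP (cat.), hν (> 500 nm), CH2Cl2, 0 °C
Reagents that add atoms: dioxygen (as sensitised singlet oxygen) O=O
Why: Schenck ene reaction, in which singlet oxygen attacks the electron-rich C6=C7 bond (C2=C3 is deactivated by two allylic oxygens and the coumarin enol ether by conjugation), removes an allylic hydrogen from C5 suprafacially with C–O bond formation at C7 and shift of the double bond to C5=C6 (E favoured because the C4 substituent takes the outside position), creates no stereocentre at the dimethyl-substituted C7, and must be expected to give the regioisomer from methyl-hydrogen abstraction as a co-product to be removed by chromatography.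

**Compound list**

1 | 1-(2-hydroxy-6-methylphenyl)ethan-1-one | CC(=O)c1c(C)cccc1O | starting material
2 | ethyl 3-(2-hydroxy-6-methylphenyl)-3-oxopropanoate (present in the flask as its sodium salt) | CCOC(=O)CC(=O)c1c(C)cccc1O | intermediate
3 | 4-hydroxy-5-methyl-2H-chromen-2-one | Oc1cc(=O)oc2cccc(C)c12 | intermediate
4 | 4-(chloromethoxy)-5-methyl-2H-chromen-2-one | ClCOc1cc(=O)oc2cccc(C)c12 | intermediate
5 | 4-methylpent-3-enoic acid | CC(C)=CCC(=O)O | starting material
6 | 1-(4-methylpent-3-enoyl)-1H-imidazole | CC(C)=CCC(=O)n1ccnc1 | intermediate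
7 | N-methoxy-N,4-dimethylpent-3-enamide | CON(C)C(=O)CC=C(C)C | intermediate
8 | lithium 3-[methoxy(methyl)amino]-6-methyl-1-(trimethylsilyl)hept-5-en-1-yn-3-olate | CC(C)=CCC(O[Li])(C#C[Si](C)(C)C)N(C)OC | intermediate
9 | 6-methyl-1-(trimethylsilyl)hept-5-en-1-yn-3-one | C[Si](C)(C)C#CC(=O)CC=C(C)C | intermediate
10 | (3R)-6-methyl-1-(trimethylsilyl)hept-5-en-1-yn-3-ol | C[Si](C)(C)C#C[C@H](O)CC=C(C)C | intermediate
11 | (3R)-6-methylhept-5-en-1-yn-3-ol | C#C[C@H](O)CC=C(C)C | intermediate
12 | tert-butyl(dimethyl){[(3R)-6-methylhept-5-en-1-yn-3-yl]oxy}silane | C#C[C@H](O[Si](C)(C)C(C)(C)C)CC=C(C)C | intermediate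
13 | {(1E,3R)-3-[(tert-butyldimethylsilyl)oxy]-2,6-dimethylhepta-1,5-dien-1-yl}dimethylalane | C/C(=C\[Al](C)C)[C@H](O[Si](C)(C)C(C)(C)C)CC=C(C)C | intermediate
14 | lithium butyl{(1E,3R)-3-[(tert-butyldimethylsilyl)oxy]-2,6-dimethylhepta-1,5-dien-1-yl}dimethylalanate | C/C(=C\[Al-](C)(C)CCCC)[C@H](O[Si](C)(C)C(C)(C)C)CC=C(C)C.[Li+] | intermediate
15 | 4-{[(2E,4R)-4-[(tert-butyldimethylsilyl)oxy]-3,7-dimethylocta-2,6-dien-1-yl]oxy}-5-methyl-2H-chromen-2-one | C/C(=C\COc1cc(=O)oc2cccc(C)c12)[C@H](O[Si](C)(C)C(C)(C)C)CC=C(C)C | intermediate
16 | 4-{[(2E,4R)-4-hydroxy-3,7-dimethylocta-2,6-dien-1-yl]oxy}-5-methyl-2H-chromen-2-one | C/C(=C\COc1cc(=O)oc2cccc(C)c12)[C@H](O)CC=C(C)C | intermediate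
17 | 4-{[(2E,4R,5E)-7-hydroperoxy-4-hydroxy-3,7-dimethylocta-2,5-dien-1-yl]oxy}-5-methyl-2H-chromen-2-one | C/C(=C\COc1cc(=O)oc2cccc(C)c12)[C@H](O)/C=C/C(C)(C)OO | target

**Summary**

Total step count: 10. Longest linear sequence: 8 steps (steps 3 to 10, from 4-methylpent-3-enoic acid); the coumarin branch (steps 1 and 2) joins at step 8.

**Steps most likely to fail**

1. Step 10. Hydrogen abstraction may be poorly regioselective: the cis-methyl hydrogens compete with C5–H, and the branched C4 substituent may tilt the balance further toward the methyl. Slow over-oxidation at C2=C3 is a further loss. Fallback, setting out from 15 and coming back at 17: the regiochemistry is fixed by ionic chemistry instead of the ene reaction. The silyl ether is kept so that the C4 oxygen cannot capture the seleniranium ion. Markovnikov peroxyselenenylation of the 6,7-olefin with N-(phenylseleno)phthalimide and 2-methoxypropan-2-yl hydroperoxide (cat. PPTS, CH2Cl2, −40 °C) should give the C6-phenylselanyl C7-peroxyketal F1. Oxidation with mCPBA at −78 °C and warming with i-Pr2NH should trigger selenoxide syn-elimination, which can only run toward C5 because C7 bears no hydrogen, giving the (5E)-allylic peroxyketal F2. Aqueous HF in MeCN at 0 °C should then remove both the 2-methoxypropyl group and the silyl group to give 17.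

2. Step 8. The alanate may attack the coumarin (lactone carbonyl, or addition–elimination at C4) instead of the CH2–Cl carbon, the displacement at this acyloxymethyl-type chloride may be sluggish, or the methylalumination next to the silyloxy group may be incomplete. Fallback, setting out from 12 and coming back at 15: the same methylalumination and ate formation are used, but the alanate is quenched with paraformaldehyde to give the allylic alcohol F3. F3 is then joined to 3 by a Mitsunobu reaction (PPh3, DIAD, THF, 0 °C), so the halves are united through the C1–O bond instead.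

3. Step 2. The ambident anion may alkylate at C3 instead of at oxygen, or the chloromethyl ether may hydrolyse and release formaldehyde, which links two coumarin units through C3. Fallback, setting out from 3 and coming back at 4: 3 is converted into the silver(I) salt F4 (AgNO3, aq. NaOH, dark), which is dried and alkylated heterogeneously with chloroiodomethane in toluene at rt; silver-assisted halide abstraction directs alkylation to oxygen under anhydrous conditions.

**Further compounds**

F1 | step 10 | 4-{[(2E,4R)-4-[(tert-butyldimethylsilyl)oxy]-7-[(2-methoxypropan-2-yl)peroxy]-3,7-dimethyl-6-(phenylselanyl)oct-2-en-1-yl]oxy}-5-methyl-2H-chromen-2-one (both C6 epimers) | C/C(=C\COc1cc(=O)oc2cccc(C)c12)[C@H](O[Si](C)(C)C(C)(C)C)CC([Se]c1ccccc1)C(C)(C)OOC(C)(C)OC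
F2 | step 10 | 4-{[(2E,4R,5E)-4-[(tert-butyldimethylsilyl)oxy]-7-[(2-methoxypropan-2-yl)peroxy]-3,7-dimethylocta-2,5-dien-1-yl]oxy}-5-methyl-2H-chromen-2-one | C/C(=C\COc1cc(=O)oc2cccc(C)c12)[C@H](O[Si](C)(C)C(C)(C)C)/C=C/C(C)(C)OOC(C)(C)OC
F3 | step 8 | (2E,4R)-4-[(tert-butyldimethylsilyl)oxy]-3,7-dimethylocta-2,6-dien-1-ol | C/C(=C\CO)[C@H](O[Si](C)(C)C(C)(C)C)CC=C(C)C
F4 | step 2 | silver(I) 5-methyl-2-oxo-2H-chromen-4-olate | [Ag+].[O-]c1cc(=O)oc2cccc(C)c12
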